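**Strategy.** Everything rests on cutting ring A (the oxepane) at the bond between its ether oxygen and the gem-dimethyl carbon. Ring B (cyclohexane) and the cis-fused C/D hydroazulenone are made separately and joined through the two-carbon linker by a Stork–Danheiser coupling. The key step is then a 7-endo epoxide opening: in a B/C/D-tricyclic enone triol carrying a 2-[(S)-3,3-dimethyloxiranyl]ethyl chain, the equatorial secondary hydroxyl of ring B attacks the tertiary epoxide carbon, closing ring A and releasing its CH–OH in one operation. It exploits the cation-stabilising Me2C–O terminus and the trans-diequatorial O/CH2 pair on the O–CH and quaternary C(CH3) atoms of ring B.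

Key step: step 21

Remark on the chemistry: ring letters are A (oxepane), B (cyclohexane), C (seven-membered carbocycle) and D (cyclopentane); compounds 1, 14 and 16, 5-bromo-2-methylpent-2-ene and the L-sorbose-derived enantiomer of the Shi ketone are assumed to be purchased.

**Ring B fragment (steps 1–8)**

Step 1
Reactants: 1 7-methyl-1,4-dioxaspiro[4.5]decan-8-one (racemic)
Product: 3 7-methyl-1,4-dioxaspiro[4.5]dec-6-en-8-one, via TMS enol ether 2 (not isolated)
Conditions: TMSCl, NaI, Et3N, MeCN, rt; then Pd(OAc)2 (10 mol %), O2 (1 atm), DMSO, 50 °C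
Reagents that add atoms: none
Why: Thermodynamic silylation gives the more substituted enol ether and Saegusa–Ito dehydrogenation then places the double bond on the methyl-bearing side, removing the only stereocenter.

Step 2
Reactants: 3 7-methyl-1,4-dioxaspiro[4.5]dec-6-en-8-one
Product: 5 (R)-4-hydroxy-3-methylcyclohex-2-en-1-one, via allylic alcohol ketal 4 (not isolated)
Conditions: (S)-2-methyl-CBS-oxazaborolidine (10 mol %), BH3·SMe2, THF, −20 °C; MeOH; then 1 M HCl, THF, 0 °C to rt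
Reagents that add atoms: water, O
Why: Corey–Bakshi–Shibata reduction, with the α-methyl alkenyl arm as the large group, should set the (R)-carbinol (the later O–CH of ring B), and acetal hydrolysis then unmasks the transposed enone.

Step 3
Reactants: 5 (R)-4-hydroxy-3-methylcyclohex-2-en-1-one
Product: 6 (R)-3-methyl-4-(triethylsilyloxy)cyclohex-2-en-1-one
Conditions: TESCl, imidazole, DMF, 0 °C
Reagents that add atoms: chlorotriethylsilane, CC[Si](Cl)(CC)CC
Why: Routine silylation of a secondary alcohol, which leaves the stereocenter untouched.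

Step 4
Reactants: 6 (R)-3-methyl-4-(triethylsilyloxy)cyclohex-2-en-1-one
Product: 9 tert-butyl 2-[(1R,2R,3R)-2-methyl-2-(4-methylpent-3-en-1-yl)-6-oxo-3-(triethylsilyloxy)cyclohexyl]acetate, via TMS enol ether 7 (not isolated), via lithium enolate 8 (not isolated)
Conditions: (4-methylpent-3-en-1-yl)MgBr (from 5-bromo-2-methylpent-2-ene, Mg), CuBr·SMe2 (20 mol %), TMSCl, HMPA, THF, −78 °C; evaporation; MeLi, THF, 0 °C; BrCH2CO2t-Bu, DMPU, −78 to −20 °C; then DBU, CH2Cl2, rt
Reagents that add atoms: (4-methylpent-3-en-1-yl)magnesium bromide, CC(C)=CCC[Mg]Br; tert-butyl bromoacetate, CC(C)(C)OC(=O)CBr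
Why: Copper-catalysed, TMSCl-accelerated conjugate addition anti to the γ-silyloxy group creates the quaternary carbon, the regiodefined enolate regenerated by MeLi is alkylated by the reactive α-bromo ester, and DBU equilibration places the new α-substituent equatorial (cis to the axial methyl, as in 8-oxodrimanes).

Step 5
Reactants: 9 tert-butyl 2-[(1R,2R,3R)-2-methyl-2-(4-methylpent-3-en-1-yl)-6-oxo-3-(triethylsilyloxy)cyclohexyl]acetate
Product: 10 tert-butyl 2-[(1R,2R,3R,6S)-6-hydroxy-2,6-dimethyl-2-(4-methylpent-3-en-1-yl)-3-(triethylsilyloxy)cyclohexyl]acetate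
Conditions: MeMgBr, CeCl3, THF, −78 to −20 °C
Reagents that add atoms: methylmagnesium bromide, C[Mg]Br
Why: Cerium-mediated 1,2-addition to the hindered ketone takes the equatorial trajectory because the axial methyl on the neighbouring quaternary carbon blocks axial attack, giving the axial tertiary alcohol while the tert-butyl ester survives.

Step 6
Reactants: 10 tert-butyl 2-[(1R,2R,3R,6S)-6-hydroxy-2,6-dimethyl-2-(4-methylpent-3-en-1-yl)-3-(triethylsilyloxy)cyclohexyl]acetate
Product: 11 tert-butyl 2-[(1R,2R,3R,6S)-2,6-dimethyl-2-(4-methylpent-3-en-1-yl)-3-(triethylsilyloxy)-6-(trimethylsilyloxy)cyclohexyl]acetate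
Conditions: N-(trimethylsilyl)imidazole, CH2Cl2, rt
Reagents that add atoms: N-(trimethylsilyl)imidazole, C[Si](C)(C)n1ccnc1
Why: Silylation of the tertiary alcohol with a strong silyl donor masks it before the primary position is activated, so no tetrahydrofuran can form later.

Step 7
Reactants: 11 tert-butyl 2-[(1R,2R,3R,6S)-2,6-dimethyl-2-(4-methylpent-3-en-1-yl)-3-(triethylsilyloxy)-6-(trimethylsilyloxy)cyclohexyl]acetate
Product: 12 2-[(1R,2R,3R,6S)-2,6-dimethyl-2-(4-methylpent-3-en-1-yl)-3-(triethylsilyloxy)-6-(trimethylsilyloxy)cyclohexyl]ethan-1-ol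
Conditions: LiAlH4, Et2O, 0 °C
Reagents that add atoms: none
Why: Hydride reduction of the ester to the primary alcohol, to which silyl ethers and the trisubstituted alkene are inert.

Step 8
Reactants: 12 2-[(1R,2R,3R,6S)-2,6-dimethyl-2-(4-methylpent-3-en-1-yl)-3-(triethylsilyloxy)-6-(trimethylsilyloxy)cyclohexyl]ethan-1-ol
Product: 13 (1R,2R,3R,6S)-1-(2-iodoethyl)-2,6-dimethyl-2-(4-methylpent-3-en-1-yl)-3-(triethylsilyloxy)-6-(trimethylsilyloxy)cyclohexane
Conditions: I2, PPh3, imidazole, CH2Cl2, 0 °C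
Reagents that add atoms: iodine, II
Why: Appel-type iodination of the primary alcohol under imidazole buffering, which the silyl ethers should tolerate.

**Ring C/D fragment (steps 9–18)**

Step 9
Reactants: 14 2-methylpent-1-en-3-one
Product: 15 triethyl[(2-methylpent-2-en-3-yl)oxy]silane
Conditions: Et3SiH, RhCl(PPh3)3 (1 mol %), THF, 50 °C
Reagents that add atoms: triethylsilane, CC[SiH](CC)CC
Why: Rhodium-catalysed 1,4-hydrosilylation of the enone gives the tetrasubstituted silyl enol ether as a single regioisomer.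

Step 10
Reactants: 15 triethyl[(2-methylpent-2-en-3-yl)oxy]silane; 16 (R)-4-[(tert-butyldimethylsilyl)oxy]cyclopent-2-en-1-one
Product: 19 (R)-4-(2-methyl-3-oxopentan-2-yl)cyclopent-2-en-1-one, via TES enol ether adduct 17 (not isolated), via silyloxy ketone 18 (not isolated)
Conditions: TMSOTf (10 mol %), CH2Cl2, −78 °C; 1 M HCl, THF, 0 °C; then DBU, CH2Cl2, 0 °C
Reagents that add atoms: none
Why: Mukaiyama–Michael addition anti to the 4-silyloxy group sets the ring-D methine that carries the quaternary CMe2 carbon, and E1cB loss of silanol at low temperature relays this chirality into the 4-substituted cyclopentenone.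

Step 11
Reactants: 19 (R)-4-(2-methyl-3-oxopentan-2-yl)cyclopent-2-en-1-one
Product: 20 (R)-2-iodo-4-(2-methyl-3-oxopentan-2-yl)cyclopent-2-en-1-one
Conditions: I2, pyridine, CH2Cl2, rt
Reagents that add atoms: iodine, II
Why: α-Iodination of the enone by pyridine-mediated addition–elimination (Johnson iodination), which does not touch the saturated ketone.

Step 12
Reactants: 20 (R)-2-iodo-4-(2-methyl-3-oxopentan-2-yl)cyclopent-2-en-1-one
Product: 21 (R)-2-methyl-4-(2-methyl-3-oxopentan-2-yl)cyclopent-2-en-1-one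
Conditions: MeZnCl, Pd(PPh3)4 (5 mol %), THF, rt
Reagents that add atoms: methylzinc chloride, C[Zn]Cl
Why: Negishi coupling of the α-iodoenone under neutral conditions, chosen to avoid base-induced epimerisation at the γ-carbon.

Step 13
Reactants: 21 (R)-2-methyl-4-(2-methyl-3-oxopentan-2-yl)cyclopent-2-en-1-one
Product: 22 2-[(1R,4S)-4-hydroxy-3-methylcyclopent-2-en-1-yl]-2-methylpentan-3-one
Conditions: NaBH4, CeCl3·7H2O, MeOH, −78 °C
Reagents that add atoms: none
Why: Luche 1,2-reduction delivers hydride anti to the bulky 4-substituent, so the hydroxyl ends up cis to it, and the hindered saturated ketone should be spared at −78 °C.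

Step 14
Reactants: 22 2-[(1R,4S)-4-hydroxy-3-methylcyclopent-2-en-1-yl]-2-methylpentan-3-one
Product: 24 ethyl 2-[(1R,5R)-2-methyl-5-(2-methyl-3-oxopentan-2-yl)cyclopent-2-en-1-yl]acetate, via ketene acetal 23 (not isolated)
Conditions: MeC(OEt)3, EtCO2H (cat.), xylene, 140 °C
Reagents that add atoms: triethyl orthoacetate, CC(OCC)(OCC)OCC
Why: The suprafacial [3,3] shift of the Johnson–Claisen rearrangement delivers the CH2CO2Et group to the later ring-fusion carbon on the face of the C–O bond, cis to the CMe2 substituent, and moves the alkene next to the ring methyl.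

Step 15
Reactants: 24 ethyl 2-[(1R,5R)-2-methyl-5-(2-methyl-3-oxopentan-2-yl)cyclopent-2-en-1-yl]acetate
Product: 25 ethyl 2-[(1R,2R,5R)-2-hydroxy-2-methyl-5-(2-methyl-3-oxopentan-2-yl)cyclopentyl]acetate
Conditions: Co(acac)2 (20 mol %), PhSiH3, O2 (1 atm), THF, rt
Reagents that add atoms: dioxygen, O=O
Why: Mukaiyama hydration is Markovnikov, and O2 should trap the tertiary radical anti to the two cis ring substituents, giving the tertiary alcohol trans to both.

Step 16
Reactants: 25 ethyl 2-[(1R,2R,5R)-2-hydroxy-2-methyl-5-(2-methyl-3-oxopentan-2-yl)cyclopentyl]acetate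
Product: 26 (1R,3aR,8aR)-1-hydroxy-1,4,4,6-tetramethyloctahydroazulene-5,7-dione (mixture at the carbon between the carbonyls)
Conditions: KOt-Bu (3 equiv), THF (0.01 M), 0 °C to rt; AcOH
Reagents that add atoms: none
Why: Intramolecular Claisen (Dieckmann-type) condensation closes ring C, because the ethyl ketone can enolise only on the ring-forming side and the dione enolate is the thermodynamic sink; the ring-fusion centres are not enolisable.

Step 17
Reactants: 26 (1R,3aR,8aR)-1-hydroxy-1,4,4,6-tetramethyloctahydroazulene-5,7-dione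
Product: 27 (1R,3aR,8aR)-1-hydroxy-7-methoxy-1,4,4,6-tetramethyl-2,3,3a,4,8,8a-hexahydroazulen-5(1H)-one
Conditions: Me2SO4, K2CO3, acetone, reflux
Reagents that add atoms: dimethyl sulfate, COS(=O)(=O)OC
Why: O-Methylation of the dione enolate by a hard electrophile should occur at the oxygen remote from the gem-dimethyl group, leaving the carbonyl next to CMe2 (vinylogous ester formation).

Step 18
Reactants: 27 (1R,3aR,8aR)-1-hydroxy-7-methoxy-1,4,4,6-tetramethyl-2,3,3a,4,8,8a-hexahydroazulen-5(1H)-one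
Product: 28 (1R,3aR,8aR)-7-methoxy-1,4,4,6-tetramethyl-1-(trimethylsilyloxy)-2,3,3a,4,8,8a-hexahydroazulen-5(1H)-one
Conditions: N-(trimethylsilyl)imidazole, CH2Cl2, rt
Reagents that add atoms: N-(trimethylsilyl)imidazole, C[Si](C)(C)n1ccnc1
Why: Silylation removes the only acidic proton before the organolithium coupling.

**Coupling and endgame (steps 19–22)**

Step 19
Reactants: 13 (1R,2R,3R,6S)-1-(2-iodoethyl)-2,6-dimethyl-2-(4-methylpent-3-en-1-yl)-3-(triethylsilyloxy)-6-(trimethylsilyloxy)cyclohexane; 28 (1R,3aR,8aR)-7-methoxy-1,4,4,6-tetramethyl-1-(trimethylsilyloxy)-2,3,3a,4,8,8a-hexahydroazulen-5(1H)-one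
Product: 31 (1R,3aR,8aR)-5-{2-[(1R,2R,3R,6S)-3,6-dihydroxy-2,6-dimethyl-2-(4-methylpent-3-en-1-yl)cyclohexyl]ethyl}-1-hydroxy-1,4,4,6-tetramethyl-2,3,3a,4,8,8a-hexahydroazulen-7(1H)-one, via alkyllithium 29 (not isolated), via lithium alkoxide 30 (not isolated)
Conditions: 13, t-BuLi (2.1 equiv), Et2O, −78 °C; then 28, THF, −78 to −20 °C; then 1 M HCl, THF, rt
Reagents that add atoms: water, O
Why: In this Stork–Danheiser sequence the primary alkyllithium from iodine–lithium exchange adds 1,2 to the only carbonyl of the vinylogous ester (no α-hydrogen on the CMe2 side), and aqueous acid then hydrolyses the enol ether, eliminates water to the transposed tetrasubstituted enone and cleaves the TES and TMS ethers, without creating a stereocenter.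

Step 20
Reactants: 31 (the enone triol of step 19)
Product: 32 (1R,3aR,8aR)-5-{2-[(1R,2R,3R,6S)-2-{2-[(2S)-3,3-dimethyloxiran-2-yl]ethyl}-3,6-dihydroxy-2,6-dimethylcyclohexyl]ethyl}-1-hydroxy-1,4,4,6-tetramethyl-2,3,3a,4,8,8a-hexahydroazulen-7(1H)-one
Conditions: L-sorbose-derived Shi ketone (30 mol %), KHSO5 (as Oxone), K2CO3, Bu4NHSO4, MeCN/CH2(OMe)2/aq. Na2B4O7 buffer, 0 °C
Reagents that add atoms: potassium peroxymonosulfate, [K+].[O-]S(=O)(=O)OO
Why: Shi epoxidation transfers oxygen under reagent control to the electron-rich trisubstituted alkene to give the (S)-epoxide, while the electron-poor tetrasubstituted enone alkene should not react.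

Step 21
Reactants: 32 (the epoxy enone triol of step 20)
Product: 33 (1R,3aR,8aR)-5-{2-[(3S,5aR,6R,7S,9aR)-3,7-dihydroxy-2,2,5a,7-tetramethyldecahydro-1-benzoxepin-6-yl]ethyl}-1-hydroxy-1,4,4,6-tetramethyl-2,3,3a,4,8,8a-hexahydroazulen-7(1H)-one
Conditions: CSA (10 mol %), CH2Cl2, −20 to 0 °C
Reagents that add atoms: none
Why: Camphorsulfonic acid activates the epoxide and the equatorial ring-B hydroxyl attacks the tertiary CMe2 carbon, while the C–O bond at the secondary epoxide carbon stays intact. The closest known reaction type is the alkyl-directed endo-selective hydroxy-epoxide cyclisation of polyether synthesis and the biomimetic oxepane closures of squalene-derived triterpenoids. Ring A closes in the 7-endo-tet mode. No stereocenter is created in the closure: the (S)-carbinol of ring A is the untouched epoxide carbon set in step 20, and the trans ring fusion follows from the existing equatorial C–O and C–CH2 bonds on ring B. The step needs 7-endo over 6-exo selectivity, which the gem-dimethyl terminus should secure by stabilising positive charge at the attacked carbon and by shielding the backside of the neighbouring secondary carbon, helped by the quaternary ring-B carbon (Thorpe–Ingold) and low temperature. The tertiary hydroxyls are poorly placed to compete and the enone is acid-stable.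

Step 22
Reactants: 33 (the ring-A-closed enone of step 21)
Product: 34 (1R,3aR,7S,8aR)-5-{2-[(3S,5aR,6R,7S,9aR)-3,7-dihydroxy-2,2,5a,7-tetramethyldecahydro-1-benzoxepin-6-yl]ethyl}-1,4,4,6-tetramethyl-1,2,3,3a,4,7,8,8a-octahydroazulene-1,7-diol (CNP0276044.4)
Conditions: (R)-2-methyl-CBS-oxazaborolidine (1 equiv), BH3·SMe2 (excess), THF, −20 °C; MeOH
Reagents that add atoms: none
Why: Corey–Bakshi–Shibata 1,2-reduction with the (R)-catalyst, the tetrasubstituted alkenyl arm acting as the large group, should give the (S)-allylic alcohol, and hydride delivery from the convex face of the cis-fused bicycle is expected to be matched.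

**Compound list**

1 | 7-methyl-1,4-dioxaspiro[4.5]decan-8-one | CC1CC2(CCC1=O)OCCO2 | starting material
2 | TMS enol ether of 1 (more substituted isomer) | CC1=C(O[Si](C)(C)C)CCC2(C1)OCCO2 | intermediate
3 | 7-methyl-1,4-dioxaspiro[4.5]dec-6-en-8-one | CC1=CC2(CCC1=O)OCCO2 | intermediate
4 | (R)-7-methyl-1,4-dioxaspiro[4.5]dec-6-en-8-ol | CC1=CC2(CC[C@H]1O)OCCO2 | intermediate
5 | (R)-4-hydroxy-3-methylcyclohex-2-en-1-one | CC1=CC(=O)CC[C@H]1O | intermediate
6 | (R)-3-methyl-4-(triethylsilyloxy)cyclohex-2-en-1-one | CC1=CC(=O)CC[C@H]1O[Si](CC)(CC)CC | intermediate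
7 | trimethyl{[(3R,4R)-3-methyl-3-(4-methylpent-3-en-1-yl)-4-(triethylsilyloxy)cyclohex-1-en-1-yl]oxy}silane | C[Si](C)(C)OC1=C[C@@](C)(CCC=C(C)C)[C@H](O[Si](CC)(CC)CC)CC1 | intermediate
8 | lithium enolate corresponding to 7 | [Li+].[O-]C1=C[C@@](C)(CCC=C(C)C)[C@H](O[Si](CC)(CC)CC)CC1 | intermediate
9 | tert-butyl 2-[(1R,2R,3R)-2-methyl-2-(4-methylpent-3-en-1-yl)-6-oxo-3-(triethylsilyloxy)cyclohexyl]acetate | CC(C)(C)OC(=O)C[C@@H]1[C@@](C)(CCC=C(C)C)[C@H](O[Si](CC)(CC)CC)CCC1=O | intermediate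
10 | tert-butyl 2-[(1R,2R,3R,6S)-6-hydroxy-2,6-dimethyl-2-(4-methylpent-3-en-1-yl)-3-(triethylsilyloxy)cyclohexyl]acetate | CC(C)(C)OC(=O)C[C@@H]1[C@@](C)(CCC=C(C)C)[C@H](O[Si](CC)(CC)CC)CC[C@]1(C)O | intermediate
11 | tert-butyl 2-[(1R,2R,3R,6S)-2,6-dimethyl-2-(4-methylpent-3-en-1-yl)-3-(triethylsilyloxy)-6-(trimethylsilyloxy)cyclohexyl]acetate | CC(C)(C)OC(=O)C[C@@H]1[C@@](C)(CCC=C(C)C)[C@H](O[Si](CC)(CC)CC)CC[C@]1(C)O[Si](C)(C)C | intermediate
12 | 2-[(1R,2R,3R,6S)-2,6-dimethyl-2-(4-methylpent-3-en-1-yl)-3-(triethylsilyloxy)-6-(trimethylsilyloxy)cyclohexyl]ethan-1-ol | OCC[C@@H]1[C@@](C)(CCC=C(C)C)[C@H](O[Si](CC)(CC)CC)CC[C@]1(C)O[Si](C)(C)C | intermediate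
13 | (1R,2R,3R,6S)-1-(2-iodoethyl)-2,6-dimethyl-2-(4-methylpent-3-en-1-yl)-3-(triethylsilyloxy)-6-(trimethylsilyloxy)cyclohexane | ICC[C@@H]1[C@@](C)(CCC=C(C)C)[C@H](O[Si](CC)(CC)CC)CC[C@]1(C)O[Si](C)(C)C | intermediate
14 | 2-methylpent-1-en-3-one | CCC(=O)C(C)=C | starting material
15 | triethyl[(2-methylpent-2-en-3-yl)oxy]silane | CCC(O[Si](CC)(CC)CC)=C(C)C | intermediate
16 | (R)-4-[(tert-butyldimethylsilyl)oxy]cyclopent-2-en-1-one | O=C1C=C[C@H](O[Si](C)(C)C(C)(C)C)C1 | starting material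
17 | TES enol ether of 18 (Mukaiyama–Michael adduct) | CCC(=O)C(C)(C)[C@@H]1C=C(O[Si](CC)(CC)CC)C[C@H]1O[Si](C)(C)C(C)(C)C | intermediate
18 | (3S,4R)-4-[(tert-butyldimethylsilyl)oxy]-3-(2-methyl-3-oxopentan-2-yl)cyclopentan-1-one | CCC(=O)C(C)(C)[C@@H]1CC(=O)C[C@H]1O[Si](C)(C)C(C)(C)C | intermediate
19 | (R)-4-(2-methyl-3-oxopentan-2-yl)cyclopent-2-en-1-one | CCC(=O)C(C)(C)[C@@H]1CC(=O)C=C1 | intermediate
20 | (R)-2-iodo-4-(2-methyl-3-oxopentan-2-yl)cyclopent-2-en-1-one | CCC(=O)C(C)(C)[C@@H]1CC(=O)C(I)=C1 | intermediate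
21 | (R)-2-methyl-4-(2-methyl-3-oxopentan-2-yl)cyclopent-2-en-1-one | CCC(=O)C(C)(C)[C@@H]1CC(=O)C(C)=C1 | intermediate
22 | 2-[(1R,4S)-4-hydroxy-3-methylcyclopent-2-en-1-yl]-2-methylpentan-3-one | CCC(=O)C(C)(C)[C@@H]1C[C@H](O)C(C)=C1 | intermediate
23 | mixed ketene acetal of 22 (O-allyl O-ethyl) | CCC(=O)C(C)(C)[C@@H]1C[C@H](OC(=C)OCC)C(C)=C1 | intermediate
24 | ethyl 2-[(1R,5R)-2-methyl-5-(2-methyl-3-oxopentan-2-yl)cyclopent-2-en-1-yl]acetate | CCC(=O)C(C)(C)[C@@H]1CC=C(C)[C@@H]1CC(=O)OCC | intermediate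
25 | ethyl 2-[(1R,2R,5R)-2-hydroxy-2-methyl-5-(2-methyl-3-oxopentan-2-yl)cyclopentyl]acetate | CCC(=O)C(C)(C)[C@@H]1CC[C@@](C)(O)[C@@H]1CC(=O)OCC | intermediate
26 | (1R,3aR,8aR)-1-hydroxy-1,4,4,6-tetramethyloctahydroazulene-5,7-dione | CC1C(=O)C(C)(C)[C@@H]2CC[C@@](C)(O)[C@@H]2CC1=O | intermediate
27 | (1R,3aR,8aR)-1-hydroxy-7-methoxy-1,4,4,6-tetramethyl-2,3,3a,4,8,8a-hexahydroazulen-5(1H)-one | COC1=C(C)C(=O)C(C)(C)[C@@H]2CC[C@@](C)(O)[C@@H]2C1 | intermediate
28 | (1R,3aR,8aR)-7-methoxy-1,4,4,6-tetramethyl-1-(trimethylsilyloxy)-2,3,3a,4,8,8a-hexahydroazulen-5(1H)-one | COC1=C(C)C(=O)C(C)(C)[C@@H]2CC[C@@](C)(O[Si](C)(C)C)[C@@H]2C1 | intermediate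
29 | alkyllithium from 13 | [Li]CC[C@@H]1[C@@](C)(CCC=C(C)C)[C@H](O[Si](CC)(CC)CC)CC[C@]1(C)O[Si](C)(C)C | intermediate
30 | lithium alkoxide from 1,2-addition of 29 to 28 (mixture at the new carbinol carbon) | [Li+].COC1=C(C)C([O-])(CC[C@@H]2[C@@](C)(CCC=C(C)C)[C@H](O[Si](CC)(CC)CC)CC[C@]2(C)O[Si](C)(C)C)C(C)(C)[C@@H]2CC[C@@](C)(O[Si](C)(C)C)[C@@H]2C1 | intermediate
31 | (1R,3aR,8aR)-5-{2-[(1R,2R,3R,6S)-3,6-dihydroxy-2,6-dimethyl-2-(4-methylpent-3-en-1-yl)cyclohexyl]ethyl}-1-hydroxy-1,4,4,6-tetramethyl-2,3,3a,4,8,8a-hexahydroazulen-7(1H)-one | CC1=C(CC[C@@H]2[C@@](C)(CCC=C(C)C)[C@H](O)CC[C@]2(C)O)C(C)(C)[C@@H]2CC[C@@](C)(O)[C@@H]2CC1=O | intermediate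
32 | (S)-epoxide of 31 at the side-chain alkene | CC1=C(CC[C@@H]2[C@@](C)(CC[C@@H]3OC3(C)C)[C@H](O)CC[C@]2(C)O)C(C)(C)[C@@H]2CC[C@@](C)(O)[C@@H]2CC1=O | intermediate
33 | (1R,3aR,8aR)-5-{2-[(3S,5aR,6R,7S,9aR)-3,7-dihydroxy-2,2,5a,7-tetramethyldecahydro-1-benzoxepin-6-yl]ethyl}-1-hydroxy-1,4,4,6-tetramethyl-2,3,3a,4,8,8a-hexahydroazulen-7(1H)-one | CC1=C(CC[C@@H]2[C@@]3(C)CC[C@H](O)C(C)(C)O[C@@H]3CC[C@]2(C)O)C(C)(C)[C@@H]2CC[C@@](C)(O)[C@@H]2CC1=O | intermediate
34 | (1R,3aR,7S,8aR)-5-{2-[(3S,5aR,6R,7S,9aR)-3,7-dihydroxy-2,2,5a,7-tetramethyldecahydro-1-benzoxepin-6-yl]ethyl}-1,4,4,6-tetramethyl-1,2,3,3a,4,7,8,8a-octahydroazulene-1,7-diol | CC1=C(CC[C@@H]2[C@@]3(C)CC[C@H](O)C(C)(C)O[C@@H]3CC[C@]2(C)O)C(C)(C)[C@@H]2CC[C@@](C)(O)[C@@H]2C[C@@H]1O | target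

**Step count and risks**

Total step count: 22. Longest linear sequence: 14 steps (steps 9–18, then 19–22).

Steps most likely to fail:

1. Step 21 (key ring closure). Competing 6-exo opening at the secondary epoxide carbon, or an acid-induced hydride shift of the epoxide, may erode the 7-endo pathway. The fallback closes the ring on the alkene instead and sets out from 31. Intramolecular alkoxymercuration with Hg(OCOCF3)2 in MeCN at −20 °C is strictly Markovnikov and joins the ring-B oxygen to the gem-dimethyl carbon; KBr work-up gives the organomercuric bromide F1. Oxidative demercuration (NaBH4, O2, DMF) gives the pentaol mixture F2, epimeric at both secondary carbinols because the enone carbonyl is reduced as well. Dess–Martin periodinane then gives the oxepanone enone F3, and NaBH4/CeCl3·7H2O reduction of both ketones from their less hindered faces comes back to the route at 34.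

2. Step 19 (fragment coupling). The alkyllithium may be consumed by proton transfer, or 1,2-addition to the hindered carbonyl may stall. The fallback is a B-alkyl Suzuki–Miyaura union that sets out from 26 and 13. NaBH4 reduction of the less hindered carbonyl of 26 gives the hydroxy ketone F4, TESOTf/2,6-lutidine gives the bis(triethylsilyl) ether F5, and KHMDS/PhNTf2 (only one side can enolise) gives the enol triflate F6. Iodide 13 is converted (t-BuLi; 9-methoxy-9-BBN) into the lithium alkylborate F7, which is coupled with F6 [PdCl2(dppf), K3PO4, DMF] to the silylated coupling product F8. HF·pyridine gives the tetraol F9, and MnO2 oxidation of its allylic alcohol comes back to the route at 31.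

3. Step 16 (ring C closure). The seven-membered ring closure may lose to intermolecular condensation or to reversible aldol addition of the ester enolate to the ketone. The fallback closes the ring as a Mukaiyama aldol and sets out from 25. TMSOTf/Et3N silylates the tertiary alcohol and soft-enolises only the ketone, giving the silyl enol ether ester F10. Reduction with i-Bu2AlH at −78 °C gives the aldehyde F11, and BF3·OEt2 in dilute CH2Cl2 at −78 °C closes the ring to the aldol F12. Dess–Martin oxidation and a dilute HCl wash (removal of the TMS ether) come back to the route at 26.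

Further compounds
F1 | step 21 | ring-A-closed organomercuric bromide (HgBr on the ring-A CH next to CMe2, mixture of epimers) | CC1=C(CC[C@@H]2[C@@]3(C)CCC([Hg]Br)C(C)(C)O[C@@H]3CC[C@]2(C)O)C(C)(C)[C@@H]2CC[C@@](C)(O)[C@@H]2CC1=O
F2 | step 21 | ring-A-closed pentaol, epimeric at both secondary carbinols | CC1=C(CC[C@@H]2[C@@]3(C)CCC(O)C(C)(C)O[C@@H]3CC[C@]2(C)O)C(C)(C)[C@@H]2CC[C@@](C)(O)[C@@H]2CC1O
F3 | step 21 | ring-A oxepan-3-one enone | CC1=C(CC[C@@H]2[C@@]3(C)CCC(=O)C(C)(C)O[C@@H]3CC[C@]2(C)O)C(C)(C)[C@@H]2CC[C@@](C)(O)[C@@H]2CC1=O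
F4 | step 19 | (1R,3aR,8aR)-1,7-dihydroxy-1,4,4,6-tetramethyloctahydroazulen-5-one (mixture at the two new centres) | CC1C(=O)C(C)(C)[C@@H]2CC[C@@](C)(O)[C@@H]2CC1O
F5 | step 19 | bis(triethylsilyl) ether of F4 | CC1C(=O)C(C)(C)[C@@H]2CC[C@@](C)(O[Si](CC)(CC)CC)[C@@H]2CC1O[Si](CC)(CC)CC
F6 | step 19 | enol triflate of F5 | CC1=C(OS(=O)(=O)C(F)(F)F)C(C)(C)[C@@H]2CC[C@@](C)(O[Si](CC)(CC)CC)[C@@H]2CC1O[Si](CC)(CC)CC
F7 | step 19 | lithium B-alkyl-B-methoxy-9-BBN borate from 13 | [Li+].CO[B-]1(CC[C@@H]2[C@@](C)(CCC=C(C)C)[C@H](O[Si](CC)(CC)CC)CC[C@]2(C)O[Si](C)(C)C)C2CCCC1CCC2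
F8 | step 19 | fully silylated Suzuki coupling product | CC1=C(CC[C@@H]2[C@@](C)(CCC=C(C)C)[C@H](O[Si](CC)(CC)CC)CC[C@]2(C)O[Si](C)(C)C)C(C)(C)[C@@H]2CC[C@@](C)(O[Si](CC)(CC)CC)[C@@H]2CC1O[Si](CC)(CC)CC
F9 | step 19 | tetraol (allylic alcohol corresponding to 31) | CC1=C(CC[C@@H]2[C@@](C)(CCC=C(C)C)[C@H](O)CC[C@]2(C)O)C(C)(C)[C@@H]2CC[C@@](C)(O)[C@@H]2CC1O
F10 | step 16 | TMS enol ether and TMS ether of 25 | CC=C(O[Si](C)(C)C)C(C)(C)[C@@H]1CC[C@@](C)(O[Si](C)(C)C)[C@@H]1CC(=O)OCC
F11 | step 16 | aldehyde from F10 | CC=C(O[Si](C)(C)C)C(C)(C)[C@@H]1CC[C@@](C)(O[Si](C)(C)C)[C@@H]1CC=O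
F12 | step 16 | ring-C aldol (TMS ether of the tertiary alcohol) | CC1C(=O)C(C)(C)[C@@H]2CC[C@@](C)(O[Si](C)(C)C)[C@@H]2CC1O
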